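## Retrosynthetic overview
1. The target is two O‑benzyl ethers away from the dibenzyl flavanone **16**. The only ring formed in the route, the dihydropyranone, is closed last by an intramolecular Mitsunobu etherification of the (S)‑β‑hydroxy ketone **15** with the unhindered 6'‑phenol. Inversion at the carbinol gives the (2R) flavanone.
2. **15** comes from a 2,6‑bis(MOM‑oxy)‑4‑methoxyphenyllithium (directed metalation of **7**) added to the (S)‑β‑silyloxy Weinreb amide **5**. The 2‑benzyloxybenzyl group is added at the symmetric ketone stage by NBS bromination and Negishi coupling, which avoids regiochemical ambiguity.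
3. **5** comes from the (S)‑β‑hydroxy ester **3**, made by ketoreductase (oxidoreductase) reduction of β‑ketoester **2**, which is made from 4'‑benzyloxyacetophenone.

Assumptions:
- The SMILES gives (2R) at C2, so the target is (R)‑configured.
- 5‑Methoxyresorcinol, 2‑hydroxybenzyl alcohol, 4'‑benzyloxyacetophenone and a commercial KRED panel are available.

## Route

**Step 1**
Reactants: 1, 4'‑(benzyloxy)acetophenone
Product: 2, ethyl 3‑[4‑(benzyloxy)phenyl]‑3‑oxopropanoate
Conditions: NaH, toluene, cat. EtOH, reflux
Reagents that add atoms: diethyl carbonate, CCOC(=O)OCC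
Why: Claisen‑type C‑acylation of the ketone enolate with diethyl carbonate gives the aryl β‑ketoester. The benzyl ether is inert.

**Step 2**
Reactants: 2
Product: 3, ethyl (S)‑3‑[4‑(benzyloxy)phenyl]‑3‑hydroxypropanoate
Conditions: (S)‑selective ketoreductase (KRED, oxidoreductase, panel hit), NADP⁺ (cat.), glucose, glucose dehydrogenase, 100 mM KPi pH 7.0, 15% DMSO, 30 °C, 24 h
Reagents that add atoms: none
Why: Enzymatic asymmetric ketone reduction delivers hydride to one face of the aryl ketone (Prelog‑type), setting the only stereocenter as (S); the NADPH is recycled by glucose/GDH, and ee is confirmed by chiral HPLC.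

**Step 3**
Reactants: 3
Product: 4, ethyl (S)‑3‑[4‑(benzyloxy)phenyl]‑3‑(tert‑butyldimethylsilyloxy)propanoate
Conditions: TBSCl, imidazole, DMF, rt, 16 h
Reagents that add atoms: TBSCl, C[Si](C)(Cl)C(C)(C)C
Why: Silylation of the secondary alcohol masks it for the organolithium step and for later acid exposure, and the stereocenter is untouched.

**Step 4**
Reactants: 4
Product: 5, (S)‑3‑[4‑(benzyloxy)phenyl]‑3‑(TBSO)‑N‑methoxy‑N‑methylpropanamide
Conditions: MeNH(OMe)·HCl, i‑PrMgCl, THF, –20 → 0 °C
Reagents that add atoms: N,O‑dimethylhydroxylamine hydrochloride, CONC.Cl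
Why: Magnesium amide transamidation of the ester (Weinreb amide formation) gives an acylating agent that stops at the ketone stage; the stereocenter is not acidic and is retained.

**Step 5**
Reactants: 6, 5‑methoxyresorcinol
Product: 7, 1,3‑bis(methoxymethoxy)‑5‑methoxybenzene
Conditions: MOMCl, i‑Pr₂NEt, CH₂Cl₂, 0 °C → rt
Reagents that add atoms: chloromethyl methyl ether, COCCl
Why: Double MOM protection masks both phenols and installs two chelating directing groups for ortho‑lithiation.

**Step 6**
Reactants: 7, and 5 (electrophile)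
Product: 8, (S)‑1‑[2,6‑bis(MOM‑oxy)‑4‑methoxyphenyl]‑3‑[4‑(benzyloxy)phenyl]‑3‑(TBSO)propan‑1‑one
Conditions: n‑BuLi (1.2 equiv), THF, –20 → 0 °C, 1 h; then 5, –78 → 0 °C; NH₄Cl quench
Reagents that add atoms: none
Why: Directed ortho‑metalation occurs at the single C–H flanked by two OMOM groups. The aryllithium then adds to the Weinreb amide (Weinreb ketone synthesis) without over‑addition; the carbinol stereocenter is not involved.

**Step 7**
Reactants: 8
Product: 9, the 3'‑bromo ketone (bromine on the ring carbon flanked by OMOM and OMe)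
Conditions: NBS (0.95 equiv), MeCN, –20 → 0 °C, dark
Reagents that add atoms: NBS, O=C1CCC(=O)N1Br
Why: Electrophilic aromatic bromination of the trialkoxyarene. The 3' and 5' positions are equivalent, so only one mono‑bromide forms.

**Step 8**
Reactants: 10, 2‑hydroxybenzyl alcohol
Product: 11, 2‑(benzyloxy)benzyl alcohol
Conditions: BnBr, K₂CO₃, acetone, reflux
Reagents that add atoms: benzyl bromide, BrCc1ccccc1
Why: Williamson etherification alkylates the more acidic phenol selectively over the benzylic alcohol.

**Step 9**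
Reactants: 11
Product: 12, 2‑(benzyloxy)benzyl bromide
Conditions: CBr₄, PPh₃, CH₂Cl₂, 0 °C
Reagents that add atoms: carbon tetrabromide, BrC(Br)(Br)Br
Why: Appel bromination converts the alcohol to the benzylic bromide under neutral conditions; the product is used crude.

**Step 10**
Reactants: 9, and 12 (via its benzylzinc reagent)
Product: 13, (S)‑ketone carrying the 3'‑[2‑(benzyloxy)benzyl] group
Conditions: (i) 12, Zn dust, LiCl, THF, 25 °C; (ii) 9, Pd‑PEPPSI‑IPent (3 mol%), THF, 50 °C, 12 h
Reagents that add atoms: none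
Why: Negishi cross‑coupling of a benzylic zinc reagent with the hindered aryl bromide forms the diarylmethane. MOM, TBS, benzyl ether and ketone groups tolerate it.

**Step 11**
Reactants: 13
Product: 14, 2',6'‑dihydroxy ketone (TBS ether retained)
Conditions: TMSOTf, 2,2'‑bipyridyl, MeCN, 0 °C → rt; then H₂O
Reagents that add atoms: none
Why: This is a mild Lewis‑acid MOM cleavage that is selective for aryl MOM acetals and leaves benzyl ethers and the silyl ether in place. Any TBS loss is harmless because Step 12 removes it anyway.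

**Step 12**
Reactants: 14
Product: 15, (S)‑β‑hydroxy ketone
Conditions: HF·pyridine, pyridine, THF, 0 °C → rt
Reagents that add atoms: none
Why: Buffered HF cleaves the silyl ether without base, avoiding retro‑aldol and elimination to the chalcone; the configuration is retained.

**Step 13**
Reactants: 15
Product: 16, (2R)‑7‑methoxy‑5‑hydroxy‑2‑[4‑(benzyloxy)phenyl]‑6‑[2‑(benzyloxy)benzyl]chroman‑4‑one
Conditions: PPh₃, DIAD, THF (0.02 M), 0 °C → rt
Reagents that add atoms: none
Why: Intramolecular Mitsunobu etherification proceeds by SN2 with inversion, so the (S)‑carbinol becomes the (2R) ether. The less hindered, more acidic 6'‑phenol closes the ring, while the benzyl‑flanked chelated 2'‑OH stays free as the 5‑OH.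

**Step 14**
Reactants: 16
Product: 17, (+)‑methylphelligrin A
Conditions: H₂ (1 atm), 10% Pd/C, EtOAc/MeOH, rt, 3 h
Reagents that add atoms: none
Why: Hydrogenolysis removes both O‑benzyl ethers under neutral conditions. The C2 stereocenter is not touched, and the flavanone does not racemize.

## Compound list
1 | 4'‑(benzyloxy)acetophenone | CC(=O)c1ccc(OCc2ccccc2)cc1 | starting material
2 | ethyl 3‑[4‑(benzyloxy)phenyl]‑3‑oxopropanoate | CCOC(=O)CC(=O)c1ccc(OCc2ccccc2)cc1 | intermediate
3 | ethyl (S)‑3‑[4‑(benzyloxy)phenyl]‑3‑hydroxypropanoate | CCOC(=O)C[C@H](O)c1ccc(OCc2ccccc2)cc1 | intermediate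
4 | ethyl (S)‑3‑[4‑(benzyloxy)phenyl]‑3‑(TBSO)propanoate | CCOC(=O)C[C@H](O[Si](C)(C)C(C)(C)C)c1ccc(OCc2ccccc2)cc1 | intermediate
5 | (S)‑3‑[4‑(benzyloxy)phenyl]‑3‑(TBSO)‑N‑methoxy‑N‑methylpropanamide | CON(C)C(=O)C[C@H](O[Si](C)(C)C(C)(C)C)c1ccc(OCc2ccccc2)cc1 | intermediate
6 | 5‑methoxyresorcinol | COc1cc(O)cc(O)c1 | starting material
7 | 1,3‑bis(methoxymethoxy)‑5‑methoxybenzene | COCOc1cc(OC)cc(OCOC)c1 | intermediate
8 | (S)‑aryl ketone, 2,6‑bis(MOMO)‑4‑OMe | COCOc1cc(OC)cc(OCOC)c1C(=O)C[C@H](O[Si](C)(C)C(C)(C)C)c1ccc(OCc2ccccc2)cc1 | intermediate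
9 | 3'‑bromo ketone | COCOc1c(Br)c(OC)cc(OCOC)c1C(=O)C[C@H](O[Si](C)(C)C(C)(C)C)c1ccc(OCc2ccccc2)cc1 | intermediate
10 | 2‑hydroxybenzyl alcohol | OCc1ccccc1O | starting material
11 | 2‑(benzyloxy)benzyl alcohol | OCc1ccccc1OCc1ccccc1 | intermediate
12 | 2‑(benzyloxy)benzyl bromide | BrCc1ccccc1OCc1ccccc1 | intermediate
13 | benzylated bis‑MOM ketone | COCOc1c(Cc2ccccc2OCc2ccccc2)c(OC)cc(OCOC)c1C(=O)C[C@H](O[Si](C)(C)C(C)(C)C)c1ccc(OCc2ccccc2)cc1 | intermediate
14 | 2',6'‑dihydroxy ketone (TBS ether) | Oc1c(Cc2ccccc2OCc2ccccc2)c(OC)cc(O)c1C(=O)C[C@H](O[Si](C)(C)C(C)(C)C)c1ccc(OCc2ccccc2)cc1 | intermediate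
15 | (S)‑β‑hydroxy ketone | Oc1c(Cc2ccccc2OCc2ccccc2)c(OC)cc(O)c1C(=O)C[C@H](O)c1ccc(OCc2ccccc2)cc1 | intermediate
16 | (2R)‑dibenzyl flavanone | O=C1C[C@H](c2ccc(OCc3ccccc3)cc2)Oc2cc(OC)c(Cc3ccccc3OCc3ccccc3)c(O)c21 | intermediate
17 | (+)‑methylphelligrin A | COc1cc2c(c(O)c1Cc1ccccc1O)C(=O)C[C@H](c1ccc(O)cc1)O2 | target

## Totals
- Total steps: 14.
- Longest linear sequence: 11 (1 → 2 → 3 → 4 → 8 → 9 → 13 → 14 → 15 → 16 → 17, via Steps 1–4, 6, 7, 10–14).

## Three steps most likely to fail
1. **Step 13, Mitsunobu ring closure.** Risks are partial SN1 racemization at the electron‑rich benzylic carbon, E1cB elimination, and closure through the wrong phenol (8‑benzyl isomer).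
   - Fallback: dehydrate 15 to the 2'‑hydroxychalcone and cyclize it with a chiral bifunctional squaramide/thiourea catalyst (asymmetric oxa‑Michael). This sets C2 by catalysis and does not depend on inversion.
2. **Step 6, aryllithium/Weinreb acylation.** The hindered aryllithium may deprotonate the α‑CH₂ and cause β‑elimination of OTBS.
   - Fallback: reduce 5 to the β‑silyloxy aldehyde (DIBAL), add the same aryllithium to give the carbinol, and oxidize with Dess–Martin periodinane. This changes the acylation to a 1,2‑addition/oxidation sequence.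
3. **Step 10, Negishi coupling on the hindered, electron‑rich bromide.** Oxidative addition may be slow, and the benzylzinc may homocouple.
   - Fallback: install the diarylmethane before acylation. Vilsmeier formylate 6, bis‑MOM protect, add 2‑(benzyloxy)phenyllithium, deoxygenate the carbinol by Barton–McCombie, and then carry out the Step 6 acylation on the benzylated arene.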